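**Plan**

1. Ring labels: B is the benzo ring at the CH= end of the cycloheptatriene, C is the benzo ring at its C(Ar)= end (it also carries the second dihydrofuran), and D is the pendant 3,5-dihydroxyphenyl ring.
2. Cuts: (i) the C(Ar)=–ring C bond of the seven-membered ring, back to an arylalkyne on ring B; (ii) in the ring-B dihydrofuran the C3–ring C, C2–C3 and C2–O bonds, back to a ring-B O-Boc aldehyde, a ring-C aryllithium and an ArCH sulfonium ylide; (iii) the same three bonds of the ring-C dihydrofuran (C3–ring D, C2–C3, C2–O).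
3. Forward order: the ring-C dihydrofuran by a three-component annulation (step 7); the ring-B dihydrofuran by the same annulation, which now joins the two halves and the last ArCH unit (step 14); the cycloheptatriene by 7-endo alkyne hydroarylation (step 15); then desilylation and demethylation.
4. Feature used: the sp3 carbon shared by the seven-membered ring and the ring-B dihydrofuran is a diarylmethine ortho to a phenolic oxygen of ring B. It is therefore the methide carbon of an ortho-quinone methide of ring B, which an aldehyde carbon plus an aryl-metal can build and a one-carbon ylide can annulate. C3 of the ring-C dihydrofuran, which lies between the two ring-C oxygens, has the same character.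
5. Stereochemistry: C2 of each dihydrofuran comes from the face of a C2-symmetric 2,5-dimethylthiolanium benzylide, and C3 from the trans-selective annulation. The two units have opposite absolute sense, (2R,3R) on ring C and (2S,3S) on ring B, so the two enantiomers of the reagent are used in turn.

Key step: step 14

Assumption: the (2R,5R)-thiolanium benzylide is taken to transfer its ArCH carbon with the same facial sense as in its stilbene-oxide-forming reaction, which corresponds to (2R) in the dihydrobenzofuran; if the sense is the reverse, salts 9 and 25 change places and nothing else changes.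

**Route**

Step 1
Reactants: 1 4-bromo-2,6-dimethoxybenzaldehyde
Product: 2 4-bromo-2,6-dihydroxybenzaldehyde
Conditions: BBr3 (3 equiv), CH2Cl2, −78 °C → rt; H2O
Reagents that add atoms: none
Why: BBr3 cleaves both aryl methyl ethers (complexation, then SN2 attack of bromide on methyl), helped by chelation to the ortho formyl oxygen, while the aldehyde and the aryl bromide are unaffected (aryl methyl ether cleavage).

Step 2
Reactants: 2 4-bromo-2,6-dihydroxybenzaldehyde
Product: 3 4-bromo-2-hydroxy-6-(triisopropylsilyloxy)benzaldehyde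
Conditions: TIPSCl (1.0 equiv), imidazole, CH2Cl2, 0 °C
Reagents that add atoms: chlorotriisopropylsilane, CC(C)[Si](Cl)(C(C)C)C(C)C
Why: The two phenols are equivalent, and after the first bulky silyl group is on, the remaining hydroxyl is locked in a hydrogen bond to the formyl oxygen, so one equivalent should stop at the mono ether (silyl ether formation).

Step 3
Reactants: 3 4-bromo-2-hydroxy-6-(triisopropylsilyloxy)benzaldehyde
Product: 4 tert-butyl 5-bromo-2-formyl-3-(triisopropylsilyloxy)phenyl carbonate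
Conditions: Boc2O, DMAP (cat.), CH2Cl2, rt
Reagents that add atoms: di-tert-butyl dicarbonate, CC(C)(C)OC(=O)OC(=O)OC(C)(C)C
Why: DMAP-catalysed O-acylation of the chelated phenol gives the aryl tert-butyl carbonate that later acts as the internal leaving group for quinone methide formation (carbonate formation).

Step 4
Reactants: 5 (2S,5S)-hexane-2,5-diol
Product: 6 (2S,5S)-hexane-2,5-diyl dimethanesulfonate
Conditions: MsCl, Et3N, CH2Cl2, −20 → 0 °C
Reagents that add atoms: methanesulfonyl chloride, CS(=O)(=O)Cl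
Why: Sulfonylation at oxygen leaves both stereocentres untouched (mesylate formation).

Step 5
Reactants: 6 (2S,5S)-hexane-2,5-diyl dimethanesulfonate
Product: 7 (2R,5R)-2,5-dimethylthiolane
Conditions: Na2S·9H2O, EtOH, rt; distillation
Reagents that add atoms: sodium sulfide, [Na+].[Na+].[S-2]
Why: Sulfide displaces the first mesylate intermolecularly and the second by 5-exo-tet closure, each by SN2 with inversion, so the (2S,5S)-dimesylate gives the trans (2R,5R)-thiolane (double nucleophilic substitution).

Step 6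
Reactants: 7 (2R,5R)-2,5-dimethylthiolane; 8 4-methoxybenzyl chloride
Product: 9 (2R,5R)-1-(4-methoxybenzyl)-2,5-dimethylthiolan-1-ium tetrafluoroborate
Conditions: AgBF4, CH2Cl2, 0 °C → rt, dark
Reagents that add atoms: silver tetrafluoroborate, [Ag+].F[B-](F)(F)F
Why: Silver-assisted ionisation of the benzylic chloride and capture by the sulfide gives the sulfonium salt; the thiolane is C2-symmetric, so sulfur is not a stereocentre and a single salt results (S-alkylation).

Step 7
Reactants: 4 tert-butyl 5-bromo-2-formyl-3-(triisopropylsilyloxy)phenyl carbonate; 10 1-bromo-3,5-dimethoxybenzene; 9 (2R,5R)-1-(4-methoxybenzyl)-2,5-dimethylthiolan-1-ium tetrafluoroborate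
Product: 16 (2R,3R)-6-bromo-3-(3,5-dimethoxyphenyl)-2-(4-methoxyphenyl)-4-(triisopropylsilyloxy)-2,3-dihydro-1-benzofuran, via 3,5-dimethoxyphenyllithium 11 (not isolated), via lithium phenoxide benzylic carbonate 12 (not isolated), via (2R,5R)-thiolanium benzylide 13 (not isolated), via ortho-quinone methide 14 (not isolated), via phenoxide sulfonium betaine 15 (not isolated)
Conditions: 10, n-BuLi, THF, −78 °C; 4, −78 °C; 13 (from 9, LiHMDS, THF, −78 °C, second flask) added by cannula; MgBr2·OEt2, −78 → −20 °C; aq NH4Cl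
Reagents that add atoms: none
Why: Proposed new method: the sequence of step 14 on a simpler pair (aryllithium addition to the O-Boc aldehyde, Boc transfer to the new alkoxide, magnesium-triggered 1,4-elimination to the ortho-quinone methide, conjugate addition of the chiral benzylide, 5-exo-tet O-alkylation with inversion), closest to the known [4+1] annulation of ortho-quinone methides with sulfonium ylides and to the organometal-triggered generation of ortho-quinone methides from O-Boc salicylaldehydes; C2 is set by the ylide face that the (2R,5R)-thiolane leaves open, C3 by the trans-selective annulation, and only the oxygen that carried the Boc group can close the ring.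

Step 8
Reactants: 17 2-bromo-4,6-dimethoxybenzaldehyde
Product: 18 2-bromo-6-hydroxy-4-methoxybenzaldehyde
Conditions: BCl3 (1.2 equiv), CH2Cl2, −78 → 0 °C; H2O
Reagents that add atoms: none
Why: BCl3 binds the formyl oxygen and cleaves only the methyl ether that can chelate, the one ortho to the aldehyde, leaving the para methoxy group (chelation-controlled mono-demethylation).

Step 9
Reactants: 18 2-bromo-6-hydroxy-4-methoxybenzaldehyde; 19 1-ethynyl-4-methoxybenzene
Product: 20 2-hydroxy-4-methoxy-6-[(4-methoxyphenyl)ethynyl]benzaldehyde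
Conditions: PdCl2(PPh3)2 (cat.), CuI (cat.), Et3N, THF, 60 °C
Reagents that add atoms: none
Why: Sonogashira coupling of the aryl bromide, activated by the ortho formyl group, with the terminal alkyne; the phenol is meta to the new alkyne and cannot cyclise onto it.

Step 10
Reactants: 20 2-hydroxy-4-methoxy-6-[(4-methoxyphenyl)ethynyl]benzaldehyde
Product: 21 tert-butyl 2-formyl-5-methoxy-3-[(4-methoxyphenyl)ethynyl]phenyl carbonate
Conditions: Boc2O, DMAP (cat.), CH2Cl2, rt
Reagents that add atoms: di-tert-butyl dicarbonate, CC(C)(C)OC(=O)OC(=O)OC(C)(C)C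
Why: DMAP-catalysed O-acylation of the chelated phenol, as in step 3 (carbonate formation).

Step 11
Reactants: 22 (2R,5R)-hexane-2,5-diol
Product: 23 (2R,5R)-hexane-2,5-diyl dimethanesulfonate
Conditions: MsCl, Et3N, CH2Cl2, −20 → 0 °C
Reagents that add atoms: methanesulfonyl chloride, CS(=O)(=O)Cl
Why: Sulfonylation at oxygen with retention at carbon (mesylate formation).

Step 12
Reactants: 23 (2R,5R)-hexane-2,5-diyl dimethanesulfonate
Product: 24 (2S,5S)-2,5-dimethylthiolane
Conditions: Na2S·9H2O, EtOH, rt; distillation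
Reagents that add atoms: sodium sulfide, [Na+].[Na+].[S-2]
Why: Double SN2 displacement with inversion at both centres, as in step 5.

Step 13
Reactants: 24 (2S,5S)-2,5-dimethylthiolane; 8 4-methoxybenzyl chloride
Product: 25 (2S,5S)-1-(4-methoxybenzyl)-2,5-dimethylthiolan-1-ium tetrafluoroborate
Conditions: AgBF4, CH2Cl2, 0 °C → rt, dark
Reagents that add atoms: silver tetrafluoroborate, [Ag+].F[B-](F)(F)F
Why: S-alkylation as in step 6; the C2-symmetric sulfide gives one salt.

Step 14
Reactants: 16 (2R,3R)-6-bromo-3-(3,5-dimethoxyphenyl)-2-(4-methoxyphenyl)-4-(triisopropylsilyloxy)-2,3-dihydro-1-benzofuran; 21 tert-butyl 2-formyl-5-methoxy-3-[(4-methoxyphenyl)ethynyl]phenyl carbonate; 25 (2S,5S)-1-(4-methoxybenzyl)-2,5-dimethylthiolan-1-ium tetrafluoroborate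
Product: 31 (2S,3S)-3-[(2R,3R)-3-(3,5-dimethoxyphenyl)-2-(4-methoxyphenyl)-4-(triisopropylsilyloxy)-2,3-dihydro-1-benzofuran-6-yl]-6-methoxy-2-(4-methoxyphenyl)-4-[(4-methoxyphenyl)ethynyl]-2,3-dihydro-1-benzofuran, via aryllithium 26 (not isolated), via lithium phenoxide benzylic carbonate 27 (not isolated), via (2S,5S)-thiolanium benzylide 28 (not isolated), via ortho-quinone methide 29 (not isolated), via phenoxide sulfonium betaine 30 (not isolated)
Conditions: 16, n-BuLi (0.98 equiv), THF, −78 °C; 21 (1.1 equiv), −78 °C; 28 (from 25, LiHMDS, THF, −78 °C, second flask, 2 equiv) added by cannula; MgBr2·OEt2, −78 → −20 °C; aq NH4Cl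
Reagents that add atoms: none
Why: Proposed new method: aryllithium 26 adds to the formyl group of 21, the alkoxide takes over the neighbouring Boc group to leave lithium phenoxide 27, MgBr2 then triggers 1,4-elimination of tert-butyl carbonate to ortho-quinone methide 29, and benzylide 28 attacks its exocyclic carbon to give betaine 30; the closest known reaction types are the organometal-triggered generation of ortho-quinone methides from O-Boc salicylaldehydes and the [4+1] annulation of ortho-quinone methides with sulfonium ylides to trans-2,3-dihydrobenzofurans. The dihydrofuran ring closes by 5-exo-tet displacement of the thiolane by the ring-B phenoxide oxygen at the ylide carbon, with inversion. The oxygen-bearing C2 is set by the ylide face that the C2-symmetric (2S,5S)-thiolane leaves open, as in the stilbene oxide synthesis with this type of reagent, and the diarylmethine C3 follows from the anti placement of the two aryl groups in conjugate addition and closure, which gives the trans ring. The step needs the aryllithium to meet only the aldehyde, which the lithium-to-magnesium switch secures because 27 should not eliminate at −78 °C, and it needs one mode of ring closure, which is fixed because only the oxygen that carried the Boc group becomes the phenoxide. The two stereocentres of 16 are remote from the reacting carbon, so the new pair is under reagent control and the minor enantiomer of 16 ends up in a separable diastereomer. The arylalkyne on ring B is a spectator and stays in place for step 15.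

Step 15
Reactants: 31 the alkyne-bearing bis(dihydrobenzofuran) of step 14
Product: 32 hexamethyl ether of the target that carries OTIPS on the ring-C phenol (seven-membered ring closed; configuration as in the target)
Conditions: [(2-biphenyl)P(t-Bu)2]Au(MeCN)SbF6 (5 mol%), CH2Cl2, rt
Reagents that add atoms: none
Why: Cationic gold(I) activates the alkyne, whose distal carbon (the one bearing the 4-methoxyphenyl group) carries the positive charge, and C7 of the ring-C benzofuran (ortho to the furan oxygen, para to OTIPS) attacks it anti to gold in a 7-endo-dig hydroarylation, a known closure of electron-rich arenes to benzo-fused seven-membered rings; protodeauration gives the ring cis-alkene, attack through C5 is blocked by the flanking OTIPS group, and no stereocentre is touched.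

Step 16
Reactants: 32 hexamethyl ether TIPS ether of the target
Product: 33 hexamethyl ether of the target with the free ring-C phenol
Conditions: TBAF, AcOH, THF, 0 °C
Reagents that add atoms: none
Why: Fluoride cleaves the aryl silyl ether and acetic acid buffers the phenoxide (desilylation).

Step 17
Reactants: 33 hexamethyl ether of the target with the free ring-C phenol
Product: 34 target CNP0325907.1
Conditions: BBr3 (excess), CH2Cl2, −78 → 0 °C; MeOH, then H2O
Reagents that add atoms: none
Why: BBr3 cleaves the six aryl methyl ethers; the benzylic C2–O bonds of the dihydrofurans may ionise reversibly but should reclose to the same, more stable trans isomers, and the C3 centres are not affected (global demethylation).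

**Compound list**

1 | 4-bromo-2,6-dimethoxybenzaldehyde | COc1cc(Br)cc(OC)c1C=O | starting material
2 | 4-bromo-2,6-dihydroxybenzaldehyde | O=Cc1c(O)cc(Br)cc1O | intermediate
3 | 4-bromo-2-hydroxy-6-(triisopropylsilyloxy)benzaldehyde | O=Cc1c(O)cc(Br)cc1O[Si](C(C)C)(C(C)C)C(C)C | intermediate
4 | tert-butyl 5-bromo-2-formyl-3-(triisopropylsilyloxy)phenyl carbonate | O=Cc1c(OC(=O)OC(C)(C)C)cc(Br)cc1O[Si](C(C)C)(C(C)C)C(C)C | intermediate
5 | (2S,5S)-hexane-2,5-diol | C[C@H](O)CC[C@H](C)O | starting material
6 | (2S,5S)-hexane-2,5-diyl dimethanesulfonate | C[C@H](OS(C)(=O)=O)CC[C@H](C)OS(C)(=O)=O | intermediate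
7 | (2R,5R)-2,5-dimethylthiolane | C[C@@H]1CC[C@@H](C)S1 | intermediate
8 | 4-methoxybenzyl chloride | COc1ccc(CCl)cc1 | starting material
9 | (2R,5R)-1-(4-methoxybenzyl)-2,5-dimethylthiolan-1-ium tetrafluoroborate | COc1ccc(C[S+]2[C@H](C)CC[C@H]2C)cc1.F[B-](F)(F)F | intermediate
10 | 1-bromo-3,5-dimethoxybenzene | COc1cc(Br)cc(OC)c1 | starting material
11 | 3,5-dimethoxyphenyllithium | [Li]c1cc(OC)cc(OC)c1 | intermediate
12 | lithium 5-bromo-2-[(tert-butoxycarbonyloxy)(3,5-dimethoxyphenyl)methyl]-3-(triisopropylsilyloxy)phenoxide | [Li+].[O-]c1cc(Br)cc(O[Si](C(C)C)(C(C)C)C(C)C)c1C(OC(=O)OC(C)(C)C)c1cc(OC)cc(OC)c1 | intermediate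
13 | (2R,5R)-2,5-dimethylthiolanium 4-methoxybenzylide | COc1ccc([CH-][S+]2[C@H](C)CC[C@H]2C)cc1 | intermediate
14 | 3-bromo-6-(3,5-dimethoxybenzylidene)-5-(triisopropylsilyloxy)cyclohexa-2,4-dien-1-one | O=C1C=C(Br)C=C(O[Si](C(C)C)(C(C)C)C(C)C)C1=Cc1cc(OC)cc(OC)c1 | intermediate
15 | betaine from 13 and 14 (phenoxide, thiolanium on the ArCH carbon) | [O-]c1cc(Br)cc(O[Si](C(C)C)(C(C)C)C(C)C)c1[C@@H](c1cc(OC)cc(OC)c1)[C@@H](c1ccc(OC)cc1)[S+]1[C@H](C)CC[C@H]1C | intermediate
16 | (2R,3R)-6-bromo-3-(3,5-dimethoxyphenyl)-2-(4-methoxyphenyl)-4-(triisopropylsilyloxy)-2,3-dihydro-1-benzofuran | Brc1cc(O[Si](C(C)C)(C(C)C)C(C)C)c2c(c1)O[C@@H](c1ccc(OC)cc1)[C@@H]2c1cc(OC)cc(OC)c1 | intermediate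
17 | 2-bromo-4,6-dimethoxybenzaldehyde | COc1cc(OC)c(C=O)c(Br)c1 | starting material
18 | 2-bromo-6-hydroxy-4-methoxybenzaldehyde | COc1cc(O)c(C=O)c(Br)c1 | intermediate
19 | 1-ethynyl-4-methoxybenzene | C#Cc1ccc(OC)cc1 | starting material
20 | 2-hydroxy-4-methoxy-6-[(4-methoxyphenyl)ethynyl]benzaldehyde | COc1ccc(C#Cc2cc(OC)cc(O)c2C=O)cc1 | intermediate
21 | tert-butyl 2-formyl-5-methoxy-3-[(4-methoxyphenyl)ethynyl]phenyl carbonate | COc1ccc(C#Cc2cc(OC)cc(OC(=O)OC(C)(C)C)c2C=O)cc1 | intermediate
22 | (2R,5R)-hexane-2,5-diol | C[C@@H](O)CC[C@@H](C)O | starting material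
23 | (2R,5R)-hexane-2,5-diyl dimethanesulfonate | C[C@@H](OS(C)(=O)=O)CC[C@@H](C)OS(C)(=O)=O | intermediate
24 | (2S,5S)-2,5-dimethylthiolane | C[C@H]1CC[C@H](C)S1 | intermediate
25 | (2S,5S)-1-(4-methoxybenzyl)-2,5-dimethylthiolan-1-ium tetrafluoroborate | COc1ccc(C[S+]2[C@@H](C)CC[C@@H]2C)cc1.F[B-](F)(F)F | intermediate
26 | 6-lithio derivative of 16 | [Li]c1cc(O[Si](C(C)C)(C(C)C)C(C)C)c2c(c1)O[C@@H](c1ccc(OC)cc1)[C@@H]2c1cc(OC)cc(OC)c1 | intermediate
27 | lithium phenoxide of the ring-B benzylic tert-butyl carbonate (adduct of 26 and 21 after Boc transfer; carbinol carbon as a mixture) | [Li+].[O-]c1cc(OC)cc(C#Cc2ccc(OC)cc2)c1C(OC(=O)OC(C)(C)C)c1cc(O[Si](C(C)C)(C(C)C)C(C)C)c2c(c1)O[C@@H](c1ccc(OC)cc1)[C@@H]2c1cc(OC)cc(OC)c1 | intermediate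
28 | (2S,5S)-2,5-dimethylthiolanium 4-methoxybenzylide | COc1ccc([CH-][S+]2[C@@H](C)CC[C@@H]2C)cc1 | intermediate
29 | ring-B ortho-quinone methide (exocyclic CH bearing the ring-C dihydrobenzofuran-6-yl group; 3-OMe, 5-arylethynyl) | COc1ccc(C#CC2=CC(OC)=CC(=O)C2=Cc2cc(O[Si](C(C)C)(C(C)C)C(C)C)c3c(c2)O[C@@H](c2ccc(OC)cc2)[C@@H]3c2cc(OC)cc(OC)c2)cc1 | intermediate
30 | betaine from 28 and 29 (ring-B phenoxide, thiolanium on the ArCH carbon) | COc1ccc(C#Cc2cc(OC)cc([O-])c2[C@H](c2cc(O[Si](C(C)C)(C(C)C)C(C)C)c3c(c2)O[C@@H](c2ccc(OC)cc2)[C@@H]3c2cc(OC)cc(OC)c2)[C@H](c2ccc(OC)cc2)[S+]2[C@@H](C)CC[C@@H]2C)cc1 | intermediate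
31 | (2S,3S)-3-[(2R,3R)-3-(3,5-dimethoxyphenyl)-2-(4-methoxyphenyl)-4-(triisopropylsilyloxy)-2,3-dihydro-1-benzofuran-6-yl]-6-methoxy-2-(4-methoxyphenyl)-4-[(4-methoxyphenyl)ethynyl]-2,3-dihydro-1-benzofuran | COc1ccc(C#Cc2cc(OC)cc3c2[C@H](c2cc(O[Si](C(C)C)(C(C)C)C(C)C)c4c(c2)O[C@@H](c2ccc(OC)cc2)[C@@H]4c2cc(OC)cc(OC)c2)[C@@H](c2ccc(OC)cc2)O3)cc1 | intermediate
32 | hexamethyl ether of the target with OTIPS on the ring-C phenol | COc1ccc(C2=Cc3cc(OC)cc4c3[C@H](c3cc(O[Si](C(C)C)(C(C)C)C(C)C)c5c(c32)O[C@@H](c2ccc(OC)cc2)[C@@H]5c2cc(OC)cc(OC)c2)[C@@H](c2ccc(OC)cc2)O4)cc1 | intermediate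
33 | hexamethyl ether of the target with the free ring-C phenol | COc1ccc(C2=Cc3cc(OC)cc4c3[C@H](c3cc(O)c5c(c32)O[C@@H](c2ccc(OC)cc2)[C@@H]5c2cc(OC)cc(OC)c2)[C@@H](c2ccc(OC)cc2)O4)cc1 | intermediate
34 | CNP0325907.1 | Oc1ccc(C2=Cc3cc(O)cc4c3[C@H](c3cc(O)c5c(c32)O[C@@H](c2ccc(O)cc2)[C@@H]5c2cc(O)cc(O)c2)[C@@H](c2ccc(O)cc2)O4)cc1 | target

**Count and risks**

Total step count: 17. Longest linear sequence: 8 steps (1 → 2 → 3 → 4 → 16 → 31 → 32 → 33 → 34).

Steps most likely to fail:

1. Step 14 (Proposed new method). What may go wrong: elimination to the quinone methide before the ylide has arrived, followed by its dimerisation; rearrangement or magnesium complexation of the benzylide; proton transfer from the doubly benzylic C3–H of 16 to the aryllithium; or weak facial control. The fallback uses known chemistry, sets out from 18 and 16, and comes back at 31. Phenol 18 is O-alkylated with 8 (K2CO3, DMF) to 2-bromo-4-methoxy-6-[(4-methoxybenzyl)oxy]benzaldehyde F1. Aryllithium 26 (from 16, n-BuLi, −78 °C) is added to give the diaryl carbinol F2, which MnO2 oxidises to the diaryl ketone F3. Condensation with hydrazine gives the hydrazone F4, and MnO2 converts it into the diaryldiazomethane F5. A chiral dirhodium tetracarboxylate (Rh2(S-PTAD)4 or its enantiomer, whichever sets C3 as in 31) then inserts the donor/donor carbene into the benzylic ether C–H bond to give the 2,3-cis dihydrobenzofuran bromide F6. Brief exposure to TFA equilibrates C2 through the 4-methoxybenzylic cation to the trans bromide F7, and Sonogashira coupling with 19 gives 31.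

2. Step 7 (Proposed new method). What may go wrong: the same processes as in step 14, plus silyl transfer from the phenolic oxygen to the new alkoxide in place of Boc transfer, and low trans selectivity at the hindered methide carbon between two oxygens. The fallback uses known chemistry, sets out from 3, and comes back at 16. Phenol 3 is O-alkylated with 8 (K2CO3, acetone) to 4-bromo-2-[(4-methoxybenzyl)oxy]-6-(triisopropylsilyloxy)benzaldehyde F8. Aryllithium 11 (from 10, n-BuLi) is added to give the diaryl carbinol F9, which MnO2 oxidises to the diaryl ketone F10. Hydrazine gives the hydrazone F11 and MnO2 the diaryldiazomethane F12. Rh2(R-PTAD)4 or its enantiomer (whichever sets C3 as R) effects the intramolecular C–H insertion to the 2,3-cis dihydrobenzofuran F13, which TFA equilibrates at C2 to the trans compound 16.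

3. Step 15. What may go wrong: closure through C5 of ring C in place of C7, 6-exo attack at the proximal alkyne carbon, or gold-promoted opening of a benzylic C–O bond. The fallback sets out from 31 and comes back at 32. Mercury(II) triflate-catalysed hydration of the alkyne (H2O, MeCN) places the carbonyl on the carbon that bears the 4-methoxyphenyl group and gives the deoxybenzoin-type ketone F14. Acid-mediated cyclodehydration (MsOH or Bi(OTf)3, CH2Cl2) then lets C7 of ring C attack the activated ketone, and loss of water gives the ring alkene of 32.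

**Further compounds**

F1 | step 14 | 2-bromo-4-methoxy-6-[(4-methoxybenzyl)oxy]benzaldehyde | COc1cc(Br)c(C=O)c(OCc2ccc(OC)cc2)c1
F2 | step 14 | diaryl carbinol from 26 and F1 | COc1cc(Br)c(C(O)c2cc(O[Si](C(C)C)(C(C)C)C(C)C)c3c(c2)O[C@@H](c2ccc(OC)cc2)[C@@H]3c2cc(OC)cc(OC)c2)c(OCc2ccc(OC)cc2)c1
F3 | step 14 | diaryl ketone from F2 | COc1cc(Br)c(C(=O)c2cc(O[Si](C(C)C)(C(C)C)C(C)C)c3c(c2)O[C@@H](c2ccc(OC)cc2)[C@@H]3c2cc(OC)cc(OC)c2)c(OCc2ccc(OC)cc2)c1
F4 | step 14 | hydrazone of F3 | COc1cc(Br)c(C(=NN)c2cc(O[Si](C(C)C)(C(C)C)C(C)C)c3c(c2)O[C@@H](c2ccc(OC)cc2)[C@@H]3c2cc(OC)cc(OC)c2)c(OCc2ccc(OC)cc2)c1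
F5 | step 14 | diaryldiazomethane from F4 | COc1cc(Br)c(C(=[N+]=[N-])c2cc(O[Si](C(C)C)(C(C)C)C(C)C)c3c(c2)O[C@@H](c2ccc(OC)cc2)[C@@H]3c2cc(OC)cc(OC)c2)c(OCc2ccc(OC)cc2)c1
F6 | step 14 | (2R,3S)-cis 4-bromo analogue of 31 (Br in place of the arylethynyl group) | Brc1cc(OC)cc2c1[C@H](c1cc(O[Si](C(C)C)(C(C)C)C(C)C)c3c(c1)O[C@@H](c1ccc(OC)cc1)[C@@H]3c1cc(OC)cc(OC)c1)[C@H](c1ccc(OC)cc1)O2
F7 | step 14 | (2S,3S)-trans 4-bromo analogue of 31 | Brc1cc(OC)cc2c1[C@H](c1cc(O[Si](C(C)C)(C(C)C)C(C)C)c3c(c1)O[C@@H](c1ccc(OC)cc1)[C@@H]3c1cc(OC)cc(OC)c1)[C@@H](c1ccc(OC)cc1)O2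
F8 | step 7 | 4-bromo-2-[(4-methoxybenzyl)oxy]-6-(triisopropylsilyloxy)benzaldehyde | O=Cc1c(OCc2ccc(OC)cc2)cc(Br)cc1O[Si](C(C)C)(C(C)C)C(C)C
F9 | step 7 | diaryl carbinol from 11 and F8 | OC(c1cc(OC)cc(OC)c1)c1c(OCc2ccc(OC)cc2)cc(Br)cc1O[Si](C(C)C)(C(C)C)C(C)C
F10 | step 7 | diaryl ketone from F9 | O=C(c1cc(OC)cc(OC)c1)c1c(OCc2ccc(OC)cc2)cc(Br)cc1O[Si](C(C)C)(C(C)C)C(C)C
F11 | step 7 | hydrazone of F10 | NN=C(c1cc(OC)cc(OC)c1)c1c(OCc2ccc(OC)cc2)cc(Br)cc1O[Si](C(C)C)(C(C)C)C(C)C
F12 | step 7 | diaryldiazomethane from F11 | [N-]=[N+]=C(c1cc(OC)cc(OC)c1)c1c(OCc2ccc(OC)cc2)cc(Br)cc1O[Si](C(C)C)(C(C)C)C(C)C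
F13 | step 7 | (2S,3R)-cis isomer of 16 | Brc1cc(O[Si](C(C)C)(C(C)C)C(C)C)c2c(c1)O[C@H](c1ccc(OC)cc1)[C@@H]2c1cc(OC)cc(OC)c1
F14 | step 15 | ketone from hydration of 31 (ArC(=O)CH2 on ring B) | COc1ccc(C(=O)Cc3cc(OC)cc4c3[C@H](c3cc(O[Si](C(C)C)(C(C)C)C(C)C)c5c(c3)O[C@@H](c2ccc(OC)cc2)[C@@H]5c2cc(OC)cc(OC)c2)[C@@H](c2ccc(OC)cc2)O4)cc1
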